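**Retrosynthetic overview**
1. Target ⇐ C-acylation of spiro trione 24 with (2S)-2-methylbutanoic acid. The trione ring ⇐ ring expansion of dispiro epoxy cyclopentanone 21 by a 1,2-acyl shift, which also creates the spiro quaternary carbon.
2. Epoxy ketone 21 ⇐ Darzens union of hydrindanone 12 with α-chloro ketone 18.
3. Hydrindanone 12 ⇐ cis-hydrindane-1,4-dione 8 (double convex-face methyl addition, silylene bridge, ozonolysis) ⇐ [3+3] annulation of (3S)-3-(nitromethyl)cyclopentanone with 3-chloro-2-(chloromethyl)propene, then Nef.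
4. Chloro ketone 18 ⇐ CBS desymmetrisation of 2-methyl-2-prenylcyclopentane-1,3-dione.
5. Ring order: cyclopentane (bought) → cyclohexane of the hydrindane → oxirane → six-membered trione ring by expansion of the cyclopentanone.

Assumption: where the sense of induction of a chiral catalyst is not certain (steps 1 and 7), the catalyst enantiomer that gives the stated configuration is used; spiro compounds are numbered as spiro[cyclohexane-1,5'-indene].

**Step 1**
Reactants: 1 cyclopent-2-en-1-one; 2 nitromethane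
Product: 3 (3S)-3-(nitromethyl)cyclopentan-1-one
Conditions: 9-amino-9-deoxy-epi-quinine (10 mol %), PhCO2H (20 mol %), MeNO2 (5 equiv), THF, rt
Reagents that add atoms: none
Why: Iminium-catalysed asymmetric Michael addition of nitromethane to a cyclic enone, in which the chiral primary amine shields one face of the iminium ion and so sets the future ring-fusion carbon C3a.

**Step 2**
Reactants: 3 (3S)-3-(nitromethyl)cyclopentan-1-one; 4 3-chloro-2-(chloromethyl)prop-1-ene
Product: 6 (3aS,7aS)-6-methylidene-4-nitrooctahydro-1H-inden-1-one, via allylic chloride 5 (not isolated)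
Conditions: Pd(PPh3)4 (5 mol %), pyrrolidine (30 mol %), K2CO3 (2.2 equiv), DMSO/THF, 25 → 45 °C
Reagents that add atoms: none
Why: Proposed new method: the soft nitronate of 3 C-allylates the π-allyl–palladium complex from 4 (Tsuji–Trost), the second allylic chloride then ionises and is captured at C2 by the pyrrolidine enamine of the ketone (only C2 closes a six-membered ring, and nitronate O-allylation is reversible under palladium), the tether on C3 delivering the new bond to the same face so the ring fusion is cis; the closest known reactions are the Pd-catalysed α,α'-annulation of ketone enamines with 2-methylenepropane-1,3-diyl diesters and the enamine-mediated intramolecular Tsuji–Trost cyclisation.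

**Step 3**
Reactants: 6 (3aS,7aS)-6-methylidene-4-nitrooctahydro-1H-inden-1-one
Product: 8 (3aS,7aS)-6-methylidenehexahydro-1H-indene-1,4(2H)-dione, via sodium nitronate 7 (not isolated)
Conditions: NaOMe, MeOH, 0 °C; then aq. TiCl3, NH4OAc (pH 5–6), 0 °C → rt; used crude
Reagents that add atoms: water, O
Why: Nef reaction in its buffered TiCl3 variant turns the secondary nitro group into the C4 ketone under conditions mild enough to keep the β,γ-methylidene and the cis ring fusion.

**Step 4**
Reactants: 8 (3aS,7aS)-6-methylidenehexahydro-1H-indene-1,4(2H)-dione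
Product: 10 cyclic diisopropylsilylene ether of (1R,3aS,4R,7aS)-1,4-dimethyl-6-methylideneoctahydro-1H-indene-1,4-diol, via dilithium diolate 9 (not isolated)
Conditions: MeLi (2.5 equiv), CeCl3, THF, −78 °C; then iPr2Si(OTf)2 (1.1 equiv), −78 → 0 °C
Reagents that add atoms: methyllithium, [Li]C; diisopropylsilyl bis(trifluoromethanesulfonate), CC(C)[Si](OS(=O)(=O)C(F)(F)F)(OS(=O)(=O)C(F)(F)F)C(C)C
Why: Non-basic organocerium 1,2-addition to both ketones occurs on the convex face, anti to the ring-fusion substituent on the neighbouring carbon, so both methyls end cis to the ring-fusion hydrogens and both oxygens on the concave face, where they lie close enough to be bridged by one silicon.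

**Step 5**
Reactants: 10 cyclic diisopropylsilylene ether of (1R,3aS,4R,7aS)-1,4-dimethyl-6-methylideneoctahydro-1H-indene-1,4-diol
Product: 12 cyclic diisopropylsilylene ether of (3R,3aS,7R,7aS)-3,7-dihydroxy-3,7-dimethyloctahydro-5H-inden-5-one, via ozonide 11 (not isolated)
Conditions: O3, CH2Cl2, −78 °C; then PPh3, −78 °C → rt
Reagents that add atoms: ozone, [O-][O+]=O
Why: Ozonolysis of the only alkene unmasks the C5 ketone, and the silyl ether on the β-oxygen blocks retro-aldol opening.

**Step 6**
Reactants: 13 2-methylcyclopentane-1,3-dione; 14 1-bromo-3-methylbut-2-ene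
Product: 15 2-methyl-2-(3-methylbut-2-en-1-yl)cyclopentane-1,3-dione
Conditions: 1 M aq. NaOH, Bu4NI (cat.), rt
Reagents that add atoms: none
Why: C-alkylation of the cyclic 1,3-dione enolate with an allylic bromide in water, the standard entry to 2,2-disubstituted cyclopentane-1,3-diones.

**Step 7**
Reactants: 15 2-methyl-2-(3-methylbut-2-en-1-yl)cyclopentane-1,3-dione
Product: 16 (2R,3R)-3-hydroxy-2-methyl-2-(3-methylbut-2-en-1-yl)cyclopentan-1-one
Conditions: (S)-2-methyl-CBS-oxazaborolidine (20 mol %), BH3·SMe2 (0.6 equiv), THF, −30 °C; MeOH quench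
Reagents that add atoms: none
Why: Corey–Bakshi–Shibata desymmetrising mono-reduction, in which the catalyst selects the 3R carbinol and hydride enters anti to the larger prenyl group, fixing the quaternary carbon as R (the minor C2 epimer is a separable diastereomer).

**Step 8**
Reactants: 16 (2R,3R)-3-hydroxy-2-methyl-2-(3-methylbut-2-en-1-yl)cyclopentan-1-one
Product: 18 (2R,3R)-5-chloro-2-methyl-2-(3-methylbut-2-en-1-yl)-3-[(triethylsilyl)oxy]cyclopentan-1-one, via bis-silyl enol ether 17 (not isolated)
Conditions: TESOTf (2.3 equiv), Et3N (3 equiv), CH2Cl2, 0 °C → rt; then NCS (1.1 equiv), 0 °C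
Reagents that add atoms: triethylsilyl trifluoromethanesulfonate, CC[Si](CC)(CC)OS(=O)(=O)C(F)(F)F; N-chlorosuccinimide, ClN1C(=O)CCC1=O
Why: O-silylation protects the carbinol against retro-aldol while the only possible silyl enol ether (C2 is quaternary) is chlorinated by NCS to the α-chloro ketone, whose C5 configuration is irrelevant.

**Step 9**
Reactants: 18 (2R,3R)-5-chloro-2-methyl-2-(3-methylbut-2-en-1-yl)-3-[(triethylsilyl)oxy]cyclopentan-1-one; 12 cyclic diisopropylsilylene ether of (3R,3aS,7R,7aS)-3,7-dihydroxy-3,7-dimethyloctahydro-5H-inden-5-one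
Product: 21 dispiro epoxy ketone (oxirane joining C5' of the hydrindane to the α-carbon of the cyclopentanone; epoxide oxygen on the concave face), via lithium enolate 19 (not isolated), via lithium aldolate 20 (not isolated)
Conditions: 18, LiN(SiMe3)2 (1.05 equiv), THF, −78 °C; then 12, −78 → 0 °C
Reagents that add atoms: none
Why: Darzens condensation in which the silylene bridge holds C7–O and C3 axial on the concave face (C7–CH3 equatorial), so the chloro enolate adds equatorially from the convex face and the alkoxide oxygen that then displaces chloride sits on the concave face, cis to C7–O.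

**Step 10**
Reactants: 21 dispiro epoxy ketone
Product: 22 (1S,3R,4R,3'R,3a'S,7'R,7a'S)-3,3',7'-trimethyl-3-(3-methylbut-2-en-1-yl)-4-[(triethylsilyl)oxy]octahydrospiro[cyclohexane-1,5'-indene]-2,6-dione 3',7'-O,O'-diisopropylsilylene ether
Conditions: BF3·OEt2 (0.3 equiv), CH2Cl2, −78 → −30 °C
Reagents that add atoms: none
Why: Lewis-acid epoxy-ketone to 1,3-diketone rearrangement (the ring expansion known for 2-alkylidenecycloalkanone oxides): the epoxide opens at the tertiary spiro carbon while the ring acyl carbon migrates anti to the leaving oxygen (inversion), so the cyclopentanone becomes the cyclohexane-1,3-dione, the migrated C2 carbonyl sits on the convex face and the new C6 carbonyl cis to C7'–O, as in the target.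

**Step 11**
Reactants: 22 silyl-protected spiro dione
Product: 23 (1S,3R,4R,3'R,3a'S,7'R,7a'S)-4,3',7'-trihydroxy-3,3',7'-trimethyl-3-(3-methylbut-2-en-1-yl)octahydrospiro[cyclohexane-1,5'-indene]-2,6-dione
Conditions: HF·pyridine, pyridine/THF, 0 °C → rt
Reagents that add atoms: none
Why: Fluoride-driven cleavage of the silylene and the triethylsilyl ether under weakly acidic conditions that avoid retro-aldol of the β-hydroxy ketone.

**Step 12**
Reactants: 23 triol dione
Product: 24 (1S,5R,3'R,3a'S,7'R,7a'S)-4,3',7'-trihydroxy-5,3',7'-trimethyl-5-(3-methylbut-2-en-1-yl)octahydrospiro[cyclohex-3-ene-1,5'-indene]-2,6-dione (enol form of the trione)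
Conditions: Dess–Martin periodinane, CH2Cl2, 0 °C → rt
Reagents that add atoms: none
Why: Dess–Martin oxidation converts the single secondary alcohol into the third ring carbonyl while the two tertiary alcohols cannot react.

**Step 13**
Reactants: 24 spiro trione (enol form); 25 (2S)-2-methylbutanoic acid
Product: 27 target, via enol ester 26 (not isolated)
Conditions: DCC (1.2 equiv), DMAP (1.2 equiv), CH2Cl2, 0 °C → rt
Reagents that add atoms: none
Why: Steglich O-acylation of the cyclic 1,3-dione enol followed by DMAP-mediated O-to-C acyl migration places the acyl group on the only carbon between two carbonyls, the hindered tertiary alcohols stay free and the mild conditions preserve the 2S centre.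

**Compound list**
1 | cyclopent-2-en-1-one | O=C1C=CCC1 | starting material
2 | nitromethane | C[N+](=O)[O-] | starting material
3 | (3S)-3-(nitromethyl)cyclopentan-1-one | O=C1C[C@H](CC1)C[N+](=O)[O-] | intermediate
4 | 3-chloro-2-(chloromethyl)prop-1-ene | C=C(CCl)CCl | starting material
5 | (3S)-3-[3-(chloromethyl)-1-nitrobut-3-en-1-yl]cyclopentan-1-one (nitro-carbon epimers) | O=C1C[C@H](CC1)C(CC(=C)CCl)[N+](=O)[O-] | intermediate
6 | (3aS,7aS)-6-methylidene-4-nitrooctahydro-1H-inden-1-one (cis-fused, C4 epimers) | C=C1C[C@H]2[C@H](CCC2=O)C([N+](=O)[O-])C1 | intermediate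
7 | sodium nitronate of 6 | C=C1C[C@H]2[C@H](CCC2=O)C(=[N+]([O-])[O-])C1.[Na+] | intermediate
8 | (3aS,7aS)-6-methylidenehexahydro-1H-indene-1,4(2H)-dione (cis-fused) | C=C1C[C@H]2[C@H](CCC2=O)C(=O)C1 | intermediate
9 | dilithium (1R,3aS,4R,7aS)-1,4-dimethyl-6-methylideneoctahydro-1H-indene-1,4-diolate | C=C1C[C@H]2[C@H](CC[C@@]2(C)[O-])[C@](C)([O-])C1.[Li+].[Li+] | intermediate
10 | cyclic diisopropylsilylene ether of (1R,3aS,4R,7aS)-1,4-dimethyl-6-methylideneoctahydro-1H-indene-1,4-diol | C=C1C[C@H]2[C@H](CC[C@@]2(C)O3)[C@](C)(O[Si]3(C(C)C)C(C)C)C1 | intermediate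
11 | ozonide of 10 (spiro-1,2,4-trioxolane at C6) | O1COOC12C[C@H]3[C@H](CC[C@@]3(C)O4)[C@](C)(O[Si]4(C(C)C)C(C)C)C2 | intermediate
12 | cyclic diisopropylsilylene ether of (3R,3aS,7R,7aS)-3,7-dihydroxy-3,7-dimethyloctahydro-5H-inden-5-one | O=C1C[C@H]2[C@H](CC[C@@]2(C)O3)[C@](C)(O[Si]3(C(C)C)C(C)C)C1 | intermediate
13 | 2-methylcyclopentane-1,3-dione | CC1C(=O)CCC1=O | starting material
14 | 1-bromo-3-methylbut-2-ene (prenyl bromide) | CC(C)=CCBr | starting material
15 | 2-methyl-2-(3-methylbut-2-en-1-yl)cyclopentane-1,3-dione | CC(C)=CCC1(C)C(=O)CCC1=O | intermediate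
16 | (2R,3R)-3-hydroxy-2-methyl-2-(3-methylbut-2-en-1-yl)cyclopentan-1-one (OH cis to prenyl) | O[C@H]1[C@@](C)(CC=C(C)C)C(=O)CC1 | intermediate
17 | (4R,5R)-5-methyl-5-(3-methylbut-2-en-1-yl)-1,4-bis[(triethylsilyl)oxy]cyclopent-1-ene | CC[Si](CC)(CC)O[C@H]1[C@@](C)(CC=C(C)C)C(O[Si](CC)(CC)CC)=CC1 | intermediate
18 | (2R,3R)-5-chloro-2-methyl-2-(3-methylbut-2-en-1-yl)-3-[(triethylsilyl)oxy]cyclopentan-1-one (C5 epimers) | CC[Si](CC)(CC)O[C@H]1[C@@](C)(CC=C(C)C)C(=O)C(Cl)C1 | intermediate
19 | lithium enolate of 18 | CC[Si](CC)(CC)O[C@H]1[C@@](C)(CC=C(C)C)C([O-])=C(Cl)C1.[Li+] | intermediate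
20 | lithium aldolate: 5-chloro ketone 18 bonded through C5 to C5' of hydrindane 12, C5'–O on the concave face (C5 epimers) | CC[Si](CC)(CC)O[C@H]1[C@@](C)(CC=C(C)C)C(=O)C(Cl)(C1)[C@@]2([O-])C[C@H]3[C@H](CC[C@@]3(C)O4)[C@](C)(O[Si]4(C(C)C)C(C)C)C2.[Li+] | intermediate
21 | dispiro epoxy ketone: oxirane joining C5' of the silylene-protected hydrindane (3'R,3a'S,7'R,7a'S) to the α-carbon of the (R,R)-methyl/prenyl/OTES cyclopentanone; epoxide O cis to C7'–O (α-carbon epimers) | CC[Si](CC)(CC)O[C@H]1[C@@](C)(CC=C(C)C)C(=O)C2(C1)O[C@@]23C[C@H]4[C@H](CC[C@@]4(C)O5)[C@](C)(O[Si]5(C(C)C)C(C)C)C3 | intermediate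
22 | (1S,3R,4R,3'R,3a'S,7'R,7a'S)-3,3',7'-trimethyl-3-(3-methylbut-2-en-1-yl)-4-[(triethylsilyl)oxy]octahydrospiro[cyclohexane-1,5'-indene]-2,6-dione 3',7'-O,O'-diisopropylsilylene ether | CC[Si](CC)(CC)O[C@H]1[C@@](C)(CC=C(C)C)C(=O)[C@]2(C[C@H]3[C@H](CC[C@@]3(C)O4)[C@](C)(O[Si]4(C(C)C)C(C)C)C2)C(=O)C1 | intermediate
23 | (1S,3R,4R,3'R,3a'S,7'R,7a'S)-4,3',7'-trihydroxy-3,3',7'-trimethyl-3-(3-methylbut-2-en-1-yl)octahydrospiro[cyclohexane-1,5'-indene]-2,6-dione | O[C@H]1[C@@](C)(CC=C(C)C)C(=O)[C@]2(C[C@H]3[C@H](CC[C@@]3(C)O)[C@](C)(O)C2)C(=O)C1 | intermediate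
24 | (1S,5R,3'R,3a'S,7'R,7a'S)-4,3',7'-trihydroxy-5,3',7'-trimethyl-5-(3-methylbut-2-en-1-yl)octahydrospiro[cyclohex-3-ene-1,5'-indene]-2,6-dione | C1=C(O)[C@@](C)(CC=C(C)C)C(=O)[C@]2(C[C@H]3[C@H](CC[C@@]3(C)O)[C@](C)(O)C2)C1=O | intermediate
25 | (2S)-2-methylbutanoic acid | CC[C@H](C)C(=O)O | starting material
26 | enol (2S)-2-methylbutanoate of 24 (ester on the C4 enol oxygen) | CC[C@H](C)C(=O)OC1=CC(=O)[C@@]2(C[C@H]3[C@H](CC[C@@]3(C)O)[C@](C)(O)C2)C(=O)[C@]1(C)CC=C(C)C | intermediate
27 | (1R,5R,3'R,3a'S,7'R,7a'S)-4,3',7'-trihydroxy-5,3',7'-trimethyl-5-(3-methylbut-2-en-1-yl)-3-[(2S)-2-methylbutanoyl]octahydrospiro[cyclohex-3-ene-1,5'-indene]-2,6-dione | CC[C@H](C)C(=O)C1=C(O)[C@@](C)(CC=C(C)C)C(=O)[C@]2(C[C@H]3[C@H](CC[C@@]3(C)O)[C@](C)(O)C2)C1=O | target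

**Totals**
Total step count: 13. Longest linear sequence: 10 steps (steps 1–5, then 9–13).

**Three steps most likely to fail**

Step 2 (the proposed new tandem annulation; risks are double allylation of the nitronate and slow enamine capture). Fallback with known chemistry, setting out from 4 and returning at 8: 1,3-dithiane is lithiated (n-BuLi) and alkylated with excess 4 to give 2-[2-(chloromethyl)prop-2-en-1-yl]-1,3-dithiane F1. Its lithio derivative adds 1,4 (THF/HMPA, −78 °C) to commercial (R)-4-(tert-butyldimethylsilyloxy)cyclopent-2-en-1-one anti to the silyloxy group, and the resulting enolate closes onto the allylic chloride on warming (Michael-initiated ring closure) to give the cis-fused 3-silyloxy dithiane ketone F2. DBU then eliminates the silanol to the enone F3, and [(Ph3P)CuH]6 reduces the enone alone to the saturated dithiane ketone F4. MeI/CaCO3 in aqueous MeCN unmasks the C4 ketone to give 8; here the absolute configuration comes from the chiral enone instead of the organocatalyst.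

Step 9 (Darzens union of two hindered partners; retro-aldol may outrun ring closure). Fallback setting out from 16 and 12 and returning at 21: 16 is silylated (TESCl, imidazole) to the ketone F5, whose cerium enolate (LDA, then CeCl3) undergoes a directed aldol addition to 12 from the convex face to give the β-hydroxy ketone F6. Double deprotonation of F6 (LDA, 2.2 equiv) and chlorination of the enolate with NCS gives the chloro alkoxide, which closes to 21; the C–C and C–Cl bonds are thus made in separate, individually known operations.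

Step 10 (competing alkyl shift or loss of stereospecificity through a free cation). Fallback setting out from 17 and 12 and returning at 22, a geminal acylation of the ketone with a 1,2-bis(silyloxy)cycloalkene (Mukaiyama aldol, then pinacol-type acyl shift): 17 is isolated, cleaved to its lithium enolate with MeLi and hydroxylated with the Davis oxaziridine to the α-hydroxy ketone F7, and TMSOTf/Et3N converts this into the enediol bis(trimethylsilyl) ether F8. F8 and 12 with BF3·OEt2 (then CF3CO2H) give the aldol at the less hindered enediol carbon from the convex face, and acyl migration anti to the leaving oxygen then gives 22 directly.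

**Further compounds**
F1 | step 2 | 2-[2-(chloromethyl)prop-2-en-1-yl]-1,3-dithiane | C=C(CCl)CC1SCCCS1
F2 | step 2 | cis-fused 3-(tert-butyldimethylsilyloxy)-6-methylidenehexahydroindan-1-one 4-(propane-1,3-diyl dithioketal), silyloxy trans to the C3a–C4 bond | C=C1C[C@H]2[C@H]([C@H](O[Si](C)(C)C(C)(C)C)CC2=O)C3(SCCCS3)C1
F3 | step 2 | cis-fused 6-methylidene-3a,4,5,6,7,7a-hexahydroinden-1-one 4-(propane-1,3-diyl dithioketal) (2,3-enone) | C=C1C[C@H]2[C@H](C=CC2=O)C3(SCCCS3)C1
F4 | step 2 | 4-(propane-1,3-diyl dithioketal) of diketone 8 | C=C1C[C@H]2[C@H](CCC2=O)C3(SCCCS3)C1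
F5 | step 9 | (2R,3R)-2-methyl-2-(3-methylbut-2-en-1-yl)-3-[(triethylsilyl)oxy]cyclopentan-1-one | CC[Si](CC)(CC)O[C@H]1[C@@](C)(CC=C(C)C)C(=O)CC1
F6 | step 9 | aldol adduct of F5 (through C5) with 12, C5'–OH on the concave face (C5 epimers) | CC[Si](CC)(CC)O[C@H]1[C@@](C)(CC=C(C)C)C(=O)C(C1)[C@@]2(O)C[C@H]3[C@H](CC[C@@]3(C)O4)[C@](C)(O[Si]4(C(C)C)C(C)C)C2
F7 | step 10 | (2R,3R)-5-hydroxy-2-methyl-2-(3-methylbut-2-en-1-yl)-3-[(triethylsilyl)oxy]cyclopentan-1-one (C5 epimers) | CC[Si](CC)(CC)O[C@H]1[C@@](C)(CC=C(C)C)C(=O)C(O)C1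
F8 | step 10 | (4R,5R)-5-methyl-5-(3-methylbut-2-en-1-yl)-4-[(triethylsilyl)oxy]-1,2-bis[(trimethylsilyl)oxy]cyclopent-1-ene | CC[Si](CC)(CC)O[C@H]1[C@@](C)(CC=C(C)C)C(O[Si](C)(C)C)=C(O[Si](C)(C)C)C1
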